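Between 0.500 min and 1.50 min the south run loses 5.8 percentage points of mono adduct, yet between 2.50 min and 6.00 min it moves by 0.3 points, far less and inside the scatter of 0.5 points.

| flask | substrate | reagent | remark | time |
|---|---|---|---|---|
| south | 1 mM | 1.1 equiv | the very flask that is asked about, followed so far |  |
| flask | 1.0 mM | 1.10 equiv |  | 20 min |

south run (percent of the substrate charged)

| time / min | mono adduct / % |
|---|---|
| 0.500 | 23.1 |
| 0.667 | 20.4 |
| 1.00 | 18.2 |
| 1.50 | 17.3 |
| 2.50 | 18.3 |
| 4.00 | 18.1 |
| 6.00 | 18.0 |

(standard deviation of a reading: 0.5 percentage points)

- the analysis behind the earlier runs scatters by 0.5 percentage points, standard deviation
- the reaction counts as stopped when no species that holds the substrate changes by six tenths of a point or more over the second half of the time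

1. the state of affairs at 20 min: stopped, and by what, or still going (forward and back rates have come level / it is still moving / all of the substrate has reacted / the reagent has run out first)
2. how much mono adduct there is at 20 min, in percent of the substrate charged

Reading down the table, the top rows fall and the bottom rows lie flat, averaging 18.1 % as a reading. The table shows a stop but not its cause, so I count the reagent in this flask: 1.10 mM against 1.0 mM of substrate. This is the reagent budget, the concentration of additions the charge can pay for, one reagent each. It stands 0.100 mM above the substrate, a narrow margin, and any second addition on the mono adduct draws on it while substrate may remain. So I take the fast additions as finished and expect the budget of 1.10 mM to run out first, which makes the reagent the limiting reagent, with the mono adduct staying near 18.1 % at 20 min. The readings do not exclude a balance.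

The forecast gives forward and back rates have come level and 18 %: “The flat level is most simply read as a balance of forward and back rates.” The forecast and I expect much the same level of mono adduct, but we name different states at 20 min.

The flask gives the reagent has run out first, with 17.6 % of mono adduct.

    reagent + mono adduct → bis adduct + released group (k = 118 /M/s)
    reagent + bis adduct → tris adduct + released group (k = 510 /M/s)
    mono adduct ⇌ isomer of the product (K = 1.96, k = 0.0441 /s)
    substrate + reagent → mono adduct + released group (k = 205 /M/s)

At 20.0 min the flask holds 0 % of its reagent charge beside 26 % of its substrate. Each addition frees one released group, so the budget says what to watch: the released group stands at 1.10 mM, level with the budget of 1.10 mM.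

In the neighbour with 0.660 equiv of reagent, the budget is 0.660 mM. That neighbour ends with 0.660 mM of released group, 0 % of its reagent charge and 14.7 % of mono adduct.

(The numbers in the tables were generated by integration for substances that don't exist.)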